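**Retrosynthetic overview**

- The strategy rests on the oxolane core of target 41. Ring atoms O1, C2, C3(OH), C4 and C5, the exocyclic carbinol carbon on C2, the vinylic CH next to it and the first CH2 of the C5 chain map onto shikimic acid 1 as O4, C4, C5, C6, C1, C3, C2 and the carboxyl carbon. The 3R,4S,5R triol becomes the carbinol O, the ring O and the 3-OH without any inversion.
- Key disconnection: the O1–C5 bond. Ozonolysis of the cyclohexene C1=C2 bond of enyne 8 (C4–OH free) gives the hemiketal 11, which carries the future vinylic carbon as an aldehyde. Silane reduction then sets C5 (2,5-trans).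
- East arm: aldehyde → alkyne → hydroxyethylation → Red-Al/I2 → methyl coupling gives the (E)-trisubstituted alkene; the acid comes from late oxidation of the primary alcohol.
- West arm: alkynylsilane → propargylic alcohol → Red-Al/NCS (Z-chloroalkene) → allylic bromide → Cu-alkynylation with propargyl alcohol → Ru trans-hydrostannation → Stille coupling with ethyl (Z)-3-iodoacrylate and lactonisation.
- Ring order: the oxolane first (step 6), the pyranone last (step 20).

Key step: step 6

**Remarks on the chemistry**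

- The alkynyl silyl group is triisopropylsilyl, not trimethylsilyl. Methanolic carbonate in step 7 would cleave an alkynyl–SiMe3 bond and leave two terminal alkynes that cannot be told apart.
- The pyranone is built on the chain (steps 18–20) instead of being brought in as a preformed stannane, because each of these steps has a fixed regio- and stereochemical outcome.
- The anomeric carbon of 11 and 13 is left undefined; both anomers converge in step 8.
- Ring positions of 2–10 use shikimate numbering; from 11 on, oxolane numbering as in the target.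
- TBS = tert-butyldimethylsilyl, TIPS = triisopropylsilyl.

**Route**

Step 1
Reactants: 1 (−)-shikimic acid
Product: 2 methyl shikimate
Conditions: MeOH, CSA (cat.), reflux
Reagents that add atoms: methanol, CO
Why: Fischer esterification of the conjugated acid; the three carbinol centres are not involved.

Step 2
Reactants: 2 methyl shikimate
Product: 3 methyl 3,5-bis-O-TBS-shikimate (C4–OH free)
Conditions: TBSCl (2.2 equiv), imidazole, DMF, 0 °C → rt
Reagents that add atoms: tert-butyldimethylsilyl chloride, CC(C)(C)[Si](C)(C)Cl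
Why: Silyl ether formation; the allylic C3–OH and the C5–OH react first, and the C4–OH, then flanked by two bulky silyl ethers, should stay free.

Step 3
Reactants: 3 methyl 3,5-bis-O-TBS-shikimate
Product: 4 allylic alcohol [(3R,4S,5R)-3,5-bis(TBSO)-4-hydroxycyclohex-1-en-1-yl]methanol
Conditions: DIBAL-H (4 equiv), CH2Cl2, −78 → 0 °C; Rochelle salt
Reagents that add atoms: none
Why: DIBAL 1,2-reduction of the enoate to the allylic alcohol; one extra equivalent is consumed by the free hydroxyl and the silyl ethers are inert.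

Step 4
Reactants: 4 allylic alcohol
Product: 5 allylic bromide (3R,4S,5R)-1-(bromomethyl)-3,5-bis(TBSO)cyclohex-1-en-4-ol
Conditions: CBr4, PPh3, 2,6-lutidine, CH2Cl2, −20 → 0 °C
Reagents that add atoms: carbon tetrabromide, BrC(Br)(Br)Br
Why: Appel bromination; the primary allylic alcohol is activated much faster than the secondary C4–OH between two silyloxy groups.

Step 5
Reactants: 5 allylic bromide; 6 1-(triisopropylsilyl)propyne
Product: 8 enyne (3R,4S,5R)-3,5-bis(TBSO)-1-[4-(triisopropylsilyl)but-3-yn-1-yl]cyclohex-1-en-4-ol, via lithiated silylpropyne 7 (not isolated)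
Conditions: 6 (2.4 equiv), n-BuLi, THF, −20 °C; then 5, −78 → −20 °C
Reagents that add atoms: 1-(triisopropylsilyl)propyne 6, CC#C[Si](C(C)C)(C(C)C)C(C)C
Why: SN2 propargylation of the primary allylic bromide; the bulky silyl group makes the lithio reagent react at its propargylic terminus (no allene), the first equivalent only deprotonates the C4–OH, and the resulting alkoxide cannot cyclise onto the bromide without forming a bridgehead alkene.

Step 6
Reactants: 8 enyne
Product: 11 lactol aldehyde (anomeric mixture), via secondary ozonide 9 (not isolated), via keto aldehyde 10 (not isolated)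
Conditions: O3, CH2Cl2, −78 °C, Sudan Red 7B end point; then PPh3, −78 °C → rt
Reagents that add atoms: ozone, [O-][O+]=O
Why: Ozone adds as a 1,3-dipole to the trisubstituted ring alkene; the primary ozonide cleaves to the C2 aldehyde and the C1 carbonyl oxide, which recombine to ozonide 9 (or the carbonyl oxide is trapped directly by the C4–OH), and PPh3 releases the 1,6-keto aldehyde 10. The C4 hydroxyl, gamma to the ketone, then adds to it in a 5-exo-trig closure, forming the O1–C5 bond and the oxolane ring as a hemiketal while the aldehyde remains on the future vinylic carbon. The closest known reaction type is ozonolysis of a cyclohexenol with capture of the new carbonyl by a ring hydroxyl as a furanose-type lactol. The only new stereocentre is the anomeric carbon, which is not controlled and is removed in step 8; the three carbinol centres from shikimic acid are not touched. The step needs chemoselectivity for the alkene over the silylalkyne, which the much higher rate of alkene ozonolysis and the dye end point should secure. It also needs site selectivity in the closure, which is fixed because only the C4–OH is free and towards the aldehyde it could only form a four-membered ring.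

Step 7
Reactants: 11 lactol aldehyde; 12 dimethyl (1-diazo-2-oxopropyl)phosphonate
Product: 13 alkynyl lactol (anomeric mixture)
Conditions: 12, K2CO3, MeOH, 0 °C → rt
Reagents that add atoms: dimethyl (1-diazo-2-oxopropyl)phosphonate 12, COP(=O)(OC)C(=[N+]=[N-])C(C)=O
Why: Ohira–Bestmann (Seyferth–Gilbert) homologation of the aldehyde to the terminal alkyne under mild carbonate conditions; the hemiketal and the TIPS-alkyne should be inert to it.

Step 8
Reactants: 13 alkynyl lactol
Product: 15 2,5-trans oxolane (2S,3R,5R)-3-(TBSO)-2-[(1R)-1-(TBSO)prop-2-yn-1-yl]-5-[4-(triisopropylsilyl)but-3-yn-1-yl]oxolane, via oxocarbenium ion 14 (not isolated)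
Conditions: Et3SiH (5 equiv), BF3·OEt2 (2 equiv), CH2Cl2, −78 → −40 °C
Reagents that add atoms: none
Why: Ionic reductive deoxygenation of the hemiketal; hydride should attack the envelope oxocarbenium ion on its inside face, cis to the pseudoaxial C3 silyloxy group, which sets C5 as R with the butynyl chain trans to both other ring substituents.

Step 9
Reactants: 15 2,5-trans oxolane; 16 ethylene oxide
Product: 18 homopropargylic alcohol (C2 side chain now CH(OTBS)–C≡C–CH2CH2OH), via lithium acetylide 17 (not isolated)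
Conditions: n-BuLi, THF, −78 °C; BF3·OEt2, then 16, −78 °C
Reagents that add atoms: ethylene oxide 16, C1CO1
Why: Yamaguchi–Hirao opening of the epoxide by the lithium acetylide with BF3 activation; only the terminal alkyne carries an acidic hydrogen.

Step 10
Reactants: 18 homopropargylic alcohol
Product: 19 triol (5R)-5-[(2S,3R,5R)-3-hydroxy-5-[4-(triisopropylsilyl)but-3-yn-1-yl]oxolan-2-yl]pent-3-yne-1,5-diol
Conditions: HCl (cat., from AcCl), MeOH, 0 °C → rt
Reagents that add atoms: none
Why: Acid-catalysed methanolysis of both TBS ethers frees the propargylic hydroxyl needed as directing group in step 11; the alkynyl C–Si bond is stable to acid.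

Step 11
Reactants: 19 triol
Product: 21 (Z)-vinyl iodide (3Z,5R)-3-iodo-5-[(2S,3R,5R)-3-hydroxy-5-[4-(triisopropylsilyl)but-3-yn-1-yl]oxolan-2-yl]pent-3-ene-1,5-diol, via alkenylaluminate 20 (not isolated)
Conditions: Red-Al (6 equiv), THF, 0 °C → rt; EtOAc; then I2, THF, −78 → 0 °C
Reagents that add atoms: iodine, II
Why: Hydroxyl-directed trans-hydroalumination followed by iodinolysis with retention; the propargylic and the homopropargylic alkoxide both place aluminium on the carbon bearing the CH2CH2O chain, hydride adds trans to it, so iodine ends up cis to the carbinol carbon, and the undirected silylalkyne is not reduced.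

Step 12
Reactants: 21 (Z)-vinyl iodide; 22 trimethylboroxine
Product: 23 (E)-trisubstituted alkene triol (3E,5R)-3-methyl-5-[(2S,3R,5R)-3-hydroxy-5-[4-(triisopropylsilyl)but-3-yn-1-yl]oxolan-2-yl]pent-3-ene-1,5-diol
Conditions: 22, Pd(dppf)Cl2 (5 mol%), K2CO3, dioxane–H2O, 80 °C
Reagents that add atoms: trimethylboroxine 22, CB1OB(C)OB(C)O1
Why: Suzuki–Miyaura methylation of the alkenyl iodide with retention of geometry, which leaves the methyl group cis to the carbinol carbon as in the target; free hydroxyls are tolerated.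

Step 13
Reactants: 23 (E)-trisubstituted alkene triol
Product: 24 terminal alkyne triol (3E,5R)-5-[(2S,3R,5R)-5-(but-3-yn-1-yl)-3-hydroxyoxolan-2-yl]-3-methylpent-3-ene-1,5-diol
Conditions: TBAF, THF, 0 °C → rt
Reagents that add atoms: none
Why: Fluoride-induced protodesilylation of the alkynylsilane; no other group in the triol reacts with fluoride.

Step 14
Reactants: 24 terminal alkyne triol
Product: 25 tris-TBS ether of 24
Conditions: TBSOTf (3.6 equiv), 2,6-lutidine, CH2Cl2, −78 → 0 °C
Reagents that add atoms: tert-butyldimethylsilyl triflate, CC(C)(C)[Si](C)(C)OS(=O)(=O)C(F)(F)F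
Why: Exhaustive silylation with the silyl triflate protects all three hydroxyls in one step and leaves the primary ether as the one most easily removed later.

Step 15
Reactants: 25 tris-TBS ether; 26 paraformaldehyde
Product: 28 propargylic alcohol (C5 chain now CH2CH2–C≡C–CH2OH), via lithium acetylide 27 (not isolated)
Conditions: n-BuLi, THF, −78 °C; then 26, −78 °C → rt
Reagents that add atoms: paraformaldehyde 26, C=O
Why: Addition of the lithium acetylide to formaldehyde; the terminal alkyne is the only acidic site.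

Step 16
Reactants: 28 propargylic alcohol
Product: 30 (Z)-chloroallylic alcohol (C5 chain CH2CH2–C(Cl)=CH–CH2OH), via alkenylaluminate 29 (not isolated)
Conditions: Red-Al, THF, 0 °C → rt; EtOAc; then NCS, THF, −78 → 0 °C
Reagents that add atoms: N-chlorosuccinimide, O=C1CCC(=O)N1Cl
Why: Hydroxyl-directed trans-hydroalumination and chlorinolysis with retention; aluminium, and then chlorine, sits on the carbon remote from the hydroxyl and cis to the CH2OH group, which gives the Z-chloroalkene.

Step 17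
Reactants: 30 (Z)-chloroallylic alcohol
Product: 31 allylic bromide (C5 chain CH2CH2–C(Cl)=CH–CH2Br)
Conditions: CBr4, PPh3, 2,6-lutidine, CH2Cl2, −20 °C
Reagents that add atoms: carbon tetrabromide, BrC(Br)(Br)Br
Why: Appel bromination of the only free, primary allylic hydroxyl; SN2′ attack at the chlorine-bearing carbon is disfavoured, so the alkene geometry is kept.

Step 18
Reactants: 31 allylic bromide; 32 propargyl alcohol
Product: 33 skipped enyne (C5 chain CH2CH2–C(Cl)=CH–CH2–C≡C–CH2OH)
Conditions: 32, CuI, NaI, K2CO3, DMF, rt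
Reagents that add atoms: propargyl alcohol 32, C#CCO
Why: Copper-mediated coupling of a copper acetylide with a primary allylic halide (1,4-enyne synthesis); substitution occurs at the unhindered CH2, not at the chlorinated gamma carbon.

Step 19
Reactants: 33 skipped enyne
Product: 34 alkenylstannane (C5 chain CH2CH2–C(Cl)=CH–CH2–CH=C(SnBu3)–CH2OH, chain CH2 cis to tin)
Conditions: [Cp*RuCl]4 (3 mol%), Bu3SnH (1.1 equiv, slow addition), CH2Cl2, rt
Reagents that add atoms: tributyltin hydride, CCCC[SnH](CCCC)CCCC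
Why: Ruthenium-catalysed hydroxyl-directed trans-hydrostannation; hydrogen bonding of the propargylic OH to the chloride ligand steers tin to the proximal alkyne carbon and hydrogen adds trans, which fixes the later exocyclic alkene geometry.

Step 20
Reactants: 34 alkenylstannane; 35 ethyl (Z)-3-iodoacrylate
Product: 37 tris-TBS pyranone (5-alkylidene-5,6-dihydro-2H-pyran-2-one in place), via hydroxy dienoate 36 (not isolated)
Conditions: 35, Pd(PPh3)4 (10 mol%), CuTC, [Ph2PO2][NBu4], DMF, rt; then PPTS (cat.), CH2Cl2, rt → 40 °C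
Reagents that add atoms: ethyl (Z)-3-iodoacrylate 35, CCOC(=O)/C=C\I
Why: Copper-assisted Stille coupling with retention at both alkenes puts the Z-acrylate cis to the chain CH2, and the hydroxymethyl group then closes onto the Z-ester to give the six-membered unsaturated lactone.

Step 21
Reactants: 37 tris-TBS pyranone
Product: 38 primary alcohol (secondary TBS ethers kept)
Conditions: HF·pyridine, pyridine, THF, 0 °C
Reagents that add atoms: none
Why: Selective desilylation; the unhindered primary TBS ether is cleaved well before the two secondary ones under buffered HF·pyridine.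

Step 22
Reactants: 38 primary alcohol
Product: 40 bis-TBS carboxylic acid, via aldehyde 39 (not isolated)
Conditions: DMP, NaHCO3, CH2Cl2, 0 °C; then NaClO2, NaH2PO4, 2-methyl-2-butene, t-BuOH–H2O, 0 °C
Reagents that add atoms: sodium chlorite, [Na+].[O-]Cl=O
Why: Buffered Dess–Martin oxidation followed at once by Pinnick oxidation takes the alcohol to the β,γ-unsaturated acid without a base strong enough to move the alkene into conjugation.

Step 23
Reactants: 40 bis-TBS carboxylic acid
Product: 41 target, (3E,5R)-5-hydroxy-5-[(2S,3R,5R)-3-hydroxy-5-[(3Z)-3-chloro-6-[(3E)-6-oxo-2H-pyran-3(6H)-ylidene]hex-3-en-1-yl]oxolan-2-yl]-3-methylpent-3-enoic acid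
Conditions: HF·pyridine (excess), THF, 0 °C → rt
Reagents that add atoms: none
Why: Acidic fluoride desilylation removes both secondary TBS ethers; the dienyl lactone and the β,γ-unsaturated acid would not survive a basic fluoride source as well.

**Compound list**

1 | (−)-shikimic acid, (3R,4S,5R)-3,4,5-trihydroxycyclohex-1-ene-1-carboxylic acid | OC(=O)C1=C[C@@H](O)[C@@H](O)[C@H](O)C1 | starting material
2 | methyl shikimate | COC(=O)C1=C[C@@H](O)[C@@H](O)[C@H](O)C1 | intermediate
3 | methyl (3R,4S,5R)-3,5-bis(tert-butyldimethylsilyloxy)-4-hydroxycyclohex-1-ene-1-carboxylate | COC(=O)C1=C[C@@H](O[Si](C)(C)C(C)(C)C)[C@@H](O)[C@H](O[Si](C)(C)C(C)(C)C)C1 | intermediate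
4 | [(3R,4S,5R)-3,5-bis(TBSO)-4-hydroxycyclohex-1-en-1-yl]methanol | OCC1=C[C@@H](O[Si](C)(C)C(C)(C)C)[C@@H](O)[C@H](O[Si](C)(C)C(C)(C)C)C1 | intermediate
5 | (3R,4S,5R)-1-(bromomethyl)-3,5-bis(TBSO)cyclohex-1-en-4-ol (shikimate numbering) | BrCC1=C[C@@H](O[Si](C)(C)C(C)(C)C)[C@@H](O)[C@H](O[Si](C)(C)C(C)(C)C)C1 | intermediate
6 | 1-(triisopropylsilyl)propyne | CC#C[Si](C(C)C)(C(C)C)C(C)C | starting material
7 | 3-lithio-1-(triisopropylsilyl)propyne (not isolated) | [Li]CC#C[Si](C(C)C)(C(C)C)C(C)C | intermediate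
8 | (3R,4S,5R)-3,5-bis(TBSO)-1-[4-(triisopropylsilyl)but-3-yn-1-yl]cyclohex-1-en-4-ol (shikimate numbering; key-step precursor) | CC(C)[Si](C(C)C)(C(C)C)C#CCCC1=C[C@@H](O[Si](C)(C)C(C)(C)C)[C@@H](O)[C@H](O[Si](C)(C)C(C)(C)C)C1 | intermediate
9 | secondary ozonide of 8 (1,2,4-trioxolane bridging former C1 and C2; bridgehead configuration undefined; not isolated) | CC(C)[Si](C(C)C)(C(C)C)C#CCCC12C[C@@H](O[Si](C)(C)C(C)(C)C)[C@H](O)[C@H](O[Si](C)(C)C(C)(C)C)C(OO1)O2 | intermediate
10 | open-chain keto aldehyde, 2,4-bis(TBSO)-3-hydroxy-6-oxo-10-(triisopropylsilyl)dec-9-ynal, C2–C4 configured as C3–C5 of 8 (not isolated) | O=C[C@@H](O[Si](C)(C)C(C)(C)C)[C@@H](O)[C@H](O[Si](C)(C)C(C)(C)C)CC(=O)CCC#C[Si](C(C)C)(C(C)C)C(C)C | intermediate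
11 | lactol aldehyde, (2S)-2-(TBSO)-2-[(2S,3R)-3-(TBSO)-5-hydroxy-5-[4-(triisopropylsilyl)but-3-yn-1-yl]oxolan-2-yl]acetaldehyde, anomeric mixture (key-step product) | O=C[C@@H](O[Si](C)(C)C(C)(C)C)[C@H]1OC(O)(CCC#C[Si](C(C)C)(C(C)C)C(C)C)C[C@H]1O[Si](C)(C)C(C)(C)C | intermediate
12 | dimethyl (1-diazo-2-oxopropyl)phosphonate (Ohira–Bestmann reagent) | COP(=O)(OC)C(=[N+]=[N-])C(C)=O | starting material
13 | alkynyl lactol: oxolane (2S,3R) with C2 = (1R)-1-(TBSO)prop-2-yn-1-yl, C3 = OTBS, C5 = OH and 4-(triisopropylsilyl)but-3-yn-1-yl, anomeric mixture | C#C[C@@H](O[Si](C)(C)C(C)(C)C)[C@H]1OC(O)(CCC#C[Si](C(C)C)(C(C)C)C(C)C)C[C@H]1O[Si](C)(C)C(C)(C)C | intermediate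
14 | cyclic oxocarbenium ion from 13 (O1=C5; not isolated) | C#C[C@@H](O[Si](C)(C)C(C)(C)C)[C@H]1[O+]=C(CCC#C[Si](C(C)C)(C(C)C)C(C)C)C[C@H]1O[Si](C)(C)C(C)(C)C | intermediate
15 | (2S,3R,5R)-3-(TBSO)-2-[(1R)-1-(TBSO)prop-2-yn-1-yl]-5-[4-(triisopropylsilyl)but-3-yn-1-yl]oxolane | C#C[C@@H](O[Si](C)(C)C(C)(C)C)[C@H]1O[C@H](CCC#C[Si](C(C)C)(C(C)C)C(C)C)C[C@H]1O[Si](C)(C)C(C)(C)C | intermediate
16 | ethylene oxide | C1CO1 | starting material
17 | lithium acetylide of 15 (not isolated) | [Li]C#C[C@@H](O[Si](C)(C)C(C)(C)C)[C@H]1O[C@H](CCC#C[Si](C(C)C)(C(C)C)C(C)C)C[C@H]1O[Si](C)(C)C(C)(C)C | intermediate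
18 | (5R)-5-(TBSO)-5-[(2S,3R,5R)-3-(TBSO)-5-[4-(triisopropylsilyl)but-3-yn-1-yl]oxolan-2-yl]pent-3-yn-1-ol | OCCC#C[C@@H](O[Si](C)(C)C(C)(C)C)[C@H]1O[C@H](CCC#C[Si](C(C)C)(C(C)C)C(C)C)C[C@H]1O[Si](C)(C)C(C)(C)C | intermediate
19 | (5R)-5-[(2S,3R,5R)-3-hydroxy-5-[4-(triisopropylsilyl)but-3-yn-1-yl]oxolan-2-yl]pent-3-yne-1,5-diol | OCCC#C[C@@H](O)[C@H]1O[C@H](CCC#C[Si](C(C)C)(C(C)C)C(C)C)C[C@H]1O | intermediate
20 | cyclic alkenylaluminate (2,5-dihydro-1,2-oxaaluminole; the other hydroxyls, present as aluminium alkoxides, are drawn as OH; not isolated) | [Na+].COCCO[Al-]1(OCCOC)O[C@@H]([C@H]2O[C@H](CCC#C[Si](C(C)C)(C(C)C)C(C)C)C[C@H]2O)C=C1CCO | intermediate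
21 | (3Z,5R)-3-iodo-5-[(2S,3R,5R)-3-hydroxy-5-[4-(triisopropylsilyl)but-3-yn-1-yl]oxolan-2-yl]pent-3-ene-1,5-diol | I/C(=C\[C@@H](O)[C@H]1O[C@H](CCC#C[Si](C(C)C)(C(C)C)C(C)C)C[C@H]1O)CCO | intermediate
22 | trimethylboroxine | CB1OB(C)OB(C)O1 | starting material
23 | (3E,5R)-3-methyl-5-[(2S,3R,5R)-3-hydroxy-5-[4-(triisopropylsilyl)but-3-yn-1-yl]oxolan-2-yl]pent-3-ene-1,5-diol | C/C(=C\[C@@H](O)[C@H]1O[C@H](CCC#C[Si](C(C)C)(C(C)C)C(C)C)C[C@H]1O)CCO | intermediate
24 | (3E,5R)-5-[(2S,3R,5R)-5-(but-3-yn-1-yl)-3-hydroxyoxolan-2-yl]-3-methylpent-3-ene-1,5-diol | C/C(=C\[C@@H](O)[C@H]1O[C@H](CCC#C)C[C@H]1O)CCO | intermediate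
25 | tris-TBS ether of 24 (primary, carbinol and oxolane C3 oxygens silylated) | C/C(=C\[C@@H](O[Si](C)(C)C(C)(C)C)[C@H]1O[C@H](CCC#C)C[C@H]1O[Si](C)(C)C(C)(C)C)CCO[Si](C)(C)C(C)(C)C | intermediate
26 | paraformaldehyde (monomer shown) | C=O | starting material
27 | lithium acetylide of 25 (not isolated) | C/C(=C\[C@@H](O[Si](C)(C)C(C)(C)C)[C@H]1O[C@H](CCC#C[Li])C[C@H]1O[Si](C)(C)C(C)(C)C)CCO[Si](C)(C)C(C)(C)C | intermediate
28 | propargylic alcohol: 25 with the C5 chain extended to CH2CH2–C≡C–CH2OH | C/C(=C\[C@@H](O[Si](C)(C)C(C)(C)C)[C@H]1O[C@H](CCC#CCO)C[C@H]1O[Si](C)(C)C(C)(C)C)CCO[Si](C)(C)C(C)(C)C | intermediate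
29 | cyclic alkenylaluminate from 28 (not isolated) | C/C(=C\[C@@H](O[Si](C)(C)C(C)(C)C)[C@H]1O[C@H](CCC2=CCO[Al-]2(OCCOC)OCCOC)C[C@H]1O[Si](C)(C)C(C)(C)C)CCO[Si](C)(C)C(C)(C)C.[Na+] | intermediate
30 | (Z)-chloroallylic alcohol: C5 chain (3Z)-3-chloro-5-hydroxypent-3-en-1-yl, three TBS ethers | C/C(=C\[C@@H](O[Si](C)(C)C(C)(C)C)[C@H]1O[C@H](CC/C(Cl)=C/CO)C[C@H]1O[Si](C)(C)C(C)(C)C)CCO[Si](C)(C)C(C)(C)C | intermediate
31 | allylic bromide: C5 chain (3Z)-5-bromo-3-chloropent-3-en-1-yl | C/C(=C\[C@@H](O[Si](C)(C)C(C)(C)C)[C@H]1O[C@H](CC/C(Cl)=C/CBr)C[C@H]1O[Si](C)(C)C(C)(C)C)CCO[Si](C)(C)C(C)(C)C | intermediate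
32 | propargyl alcohol | C#CCO | starting material
33 | skipped enyne: C5 chain (3Z)-3-chloro-8-hydroxyoct-3-en-6-yn-1-yl | C/C(=C\[C@@H](O[Si](C)(C)C(C)(C)C)[C@H]1O[C@H](CC/C(Cl)=C/CC#CCO)C[C@H]1O[Si](C)(C)C(C)(C)C)CCO[Si](C)(C)C(C)(C)C | intermediate
34 | alkenylstannane: C5 chain (3Z,6Z)-3-chloro-8-hydroxy-7-(tributylstannyl)octa-3,6-dien-1-yl (chain CH2 cis to tin) | C/C(=C\[C@@H](O[Si](C)(C)C(C)(C)C)[C@H]1O[C@H](CC/C(Cl)=C/C/C=C(\[Sn](CCCC)(CCCC)CCCC)CO)C[C@H]1O[Si](C)(C)C(C)(C)C)CCO[Si](C)(C)C(C)(C)C | intermediate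
35 | ethyl (Z)-3-iodoacrylate | CCOC(=O)/C=C\I | starting material
36 | hydroxy dienoate: ethyl (2Z)-dienoate with the hydroxymethyl group on C4 and the chain CH2 cis to C3 (not isolated) | C/C(=C\[C@@H](O[Si](C)(C)C(C)(C)C)[C@H]1O[C@H](CC/C(Cl)=C/C/C=C(\C=C/C(=O)OCC)CO)C[C@H]1O[Si](C)(C)C(C)(C)C)CCO[Si](C)(C)C(C)(C)C | intermediate
37 | tris-TBS pyranone: C5 chain (3Z)-3-chloro-6-[(3E)-6-oxo-2H-pyran-3(6H)-ylidene]hex-3-en-1-yl | C/C(=C\[C@@H](O[Si](C)(C)C(C)(C)C)[C@H]1O[C@H](CC/C(Cl)=C/C/C=C2\C=CC(=O)OC2)C[C@H]1O[Si](C)(C)C(C)(C)C)CCO[Si](C)(C)C(C)(C)C | intermediate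
38 | primary alcohol: 37 without the primary TBS group | C/C(=C\[C@@H](O[Si](C)(C)C(C)(C)C)[C@H]1O[C@H](CC/C(Cl)=C/C/C=C2\C=CC(=O)OC2)C[C@H]1O[Si](C)(C)C(C)(C)C)CCO | intermediate
39 | β,γ-unsaturated aldehyde from 38 (not isolated) | C/C(=C\[C@@H](O[Si](C)(C)C(C)(C)C)[C@H]1O[C@H](CC/C(Cl)=C/C/C=C2\C=CC(=O)OC2)C[C@H]1O[Si](C)(C)C(C)(C)C)CC=O | intermediate
40 | bis-TBS ether of the target acid | C/C(=C\[C@@H](O[Si](C)(C)C(C)(C)C)[C@H]1O[C@H](CC/C(Cl)=C/C/C=C2\C=CC(=O)OC2)C[C@H]1O[Si](C)(C)C(C)(C)C)CC(=O)O | intermediate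
41 | CNP0180366.1, (3E,5R)-5-hydroxy-5-[(2S,3R,5R)-3-hydroxy-5-[(3Z)-3-chloro-6-[(3E)-6-oxo-2H-pyran-3(6H)-ylidene]hex-3-en-1-yl]oxolan-2-yl]-3-methylpent-3-enoic acid | C/C(=C\[C@@H](O)[C@H]1O[C@H](CC/C(Cl)=C/C/C=C2\C=CC(=O)OC2)C[C@H]1O)CC(=O)O | target

**Step count**

Total steps: 23. Longest linear sequence: 23 steps from (−)-shikimic acid 1; all coupling partners (6, 12, 16, 22, 26, 32, 35) are purchased.

**Steps most likely to fail**

1. Step 8, poor facial selectivity in the hydride transfer. The hydride must enter on the face that carries both the C3 silyloxy group and the bulky C2 side chain. If the side chain shields that face, the 2,5-cis oxolane would form. Fallback, from 13 back to 15, with the hydride delivered from a tether on that same face: treatment of 13 with CSA in methanol should remove both TBS groups and convert the hemiketal into the methyl ketal diol F1. Chlorodiisopropylsilane and imidazole would then give the bis(diisopropylsilyl) ether F2. BF3·OEt2 in CH2Cl2 at −78 °C ionises the ketal, and the Si–H group on the C3 oxygen transfers hydride through a six-membered transition state to the face it occupies; methanolic HCl work-up strips the silicon residues to give the 2,5-trans diol F3. TBSOTf and 2,6-lutidine convert this into 15.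

2. Step 19, loss of regiocontrol or of the substrate in the hydrostannation. Tin may be delivered distal to the hydroxyl, the doubly activated CH2 of the skipped enyne may let the unsaturation migrate, or the product may protodestannylate. Fallback, from 31 back to 34, which avoids the alkyne: palladium-catalysed addition of hexabutylditin to propargyl alcohol 32 (Pd(PPh3)4, THF, reflux) gives (Z)-2,3-bis(tributylstannyl)prop-2-en-1-ol F4. A Stille coupling of allylic bromide 31 with an excess of F4 (Pd2(dba)3, AsPh3, THF–NMP, rt → 40 °C) should occur at the unhindered terminal tin. Because the two tin atoms are cis, the remaining internal tin is cis to the new chain, which is stannane 34; compound 33 is bypassed.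

3. Step 7, base-induced damage to the lactol aldehyde. Methanolic carbonate may epimerise the α-silyloxy aldehyde or eliminate silanolate from the ring-opened β-silyloxy ketone tautomer. Fallback, from 11 back to 18, under non-basic conditions: Ramirez olefination of 11 (CBr4, PPh3, Zn, CH2Cl2, 0 °C) gives the dibromoalkene lactol F5. The same Et3SiH/BF3·OEt2 reduction gives the dibromoalkene oxolane F6. n-BuLi (2.2 equiv, THF, −78 °C) then converts F6 by Corey–Fuchs elimination and rearrangement into lithium acetylide 17, which is trapped in the same flask with BF3·OEt2 and ethylene oxide 16 to give 18.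

**Further compounds**

F1 | step 8 | methyl ketal diol: (2S,3R)-2-[(1R)-1-hydroxyprop-2-yn-1-yl]-5-methoxy-5-[4-(triisopropylsilyl)but-3-yn-1-yl]oxolan-3-ol | C#C[C@@H](O)[C@H]1OC(OC)(CCC#C[Si](C(C)C)(C(C)C)C(C)C)C[C@H]1O
F2 | step 8 | bis(diisopropylsilyl) ether of F1 | C#C[C@@H](O[SiH](C(C)C)C(C)C)[C@H]1OC(OC)(CCC#C[Si](C(C)C)(C(C)C)C(C)C)C[C@H]1O[SiH](C(C)C)C(C)C
F3 | step 8 | (2S,3R,5R)-2-[(1R)-1-hydroxyprop-2-yn-1-yl]-5-[4-(triisopropylsilyl)but-3-yn-1-yl]oxolan-3-ol | C#C[C@@H](O)[C@H]1O[C@H](CCC#C[Si](C(C)C)(C(C)C)C(C)C)C[C@H]1O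
F4 | step 19 | (Z)-2,3-bis(tributylstannyl)prop-2-en-1-ol | OC/C(=C/[Sn](CCCC)(CCCC)CCCC)[Sn](CCCC)(CCCC)CCCC
F5 | step 7 | dibromoalkene lactol: 11 with CH=CBr2 in place of CHO | BrC(Br)=C[C@@H](O[Si](C)(C)C(C)(C)C)[C@H]1OC(O)(CCC#C[Si](C(C)C)(C(C)C)C(C)C)C[C@H]1O[Si](C)(C)C(C)(C)C
F6 | step 7 | dibromoalkene oxolane: 15 with CH=CBr2 in place of C≡CH | BrC(Br)=C[C@@H](O[Si](C)(C)C(C)(C)C)[C@H]1O[C@H](CCC#C[Si](C(C)C)(C(C)C)C(C)C)C[C@H]1O[Si](C)(C)C(C)(C)C
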